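Both stereocentres are traced back to one racemic keto ester. Its C7 is an aryl ketone on ring A. Its C8 lies between that ketone and the C9 ester, carries the ether oxygen of ring B, and holds an acidic hydrogen that epimerises through the enol. A ketoreductase reduces one C8 enantiomer on one carbonyl face while the other keeps racemising. One operation should therefore turn the whole racemate into the anti (2R,3R) hydroxy ester and fix C7 and C8 together. The precursor is built without stereocontrol by malonate acylation, diazo transfer and carbene O–H insertion into the hindered phenol. One hydride reduction then delivers the diol.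

Key step: step 6

Remark on the chemistry: neolignan numbering is used for the chain (C7 benzylic, C8 ether-bearing, C9 terminal). Ring A is the 4-oxygenated 3,5-dimethoxyphenyl ring on C7; ring B is the 4-allyl-2,6-dimethoxyphenyl ring on the C8 oxygen. The ketoreductase is assumed to be identified by screening a panel.

Step 1
Reactants: 1 syringic acid (4-hydroxy-3,5-dimethoxybenzoic acid)
Product: 2 4-acetoxy-3,5-dimethoxybenzoic acid
Conditions: Ac2O, pyridine, DMAP (cat.), rt; aq. HCl work-up
Reagents that add atoms: acetic anhydride, CC(=O)OC(C)=O
Why: DMAP-catalysed O-acetylation of the phenol (nucleophilic acyl substitution) should be clean, the carboxylic acid is recovered unchanged after the acidic aqueous work-up, and the acetate keeps the later C7 ketone from being deactivated as a phenoxide.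

Step 2
Reactants: 2 4-acetoxy-3,5-dimethoxybenzoic acid
Product: 3 4-acetoxy-3,5-dimethoxybenzoyl chloride
Conditions: (COCl)2, DMF (cat.), CH2Cl2, 0 °C to rt; evaporated and used crude
Reagents that add atoms: oxalyl chloride, O=C(Cl)C(Cl)=O
Why: Acid chloride formation under Vilsmeier-type DMF catalysis gives only gaseous by-products and leaves the aryl acetate and the methyl ethers untouched.

Step 3
Reactants: 3 4-acetoxy-3,5-dimethoxybenzoyl chloride; 4 potassium ethyl malonate
Product: 6 ethyl 3-(4-acetoxy-3,5-dimethoxyphenyl)-3-oxopropanoate, via acylmalonic half ester 5 (not isolated)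
Conditions: 4 (2 equiv), MgCl2, Et3N, MeCN, 0 °C to rt; then 3, 0 °C to rt; 1 M HCl work-up
Reagents that add atoms: none
Why: Decarboxylative Claisen-type C-acylation of the malonate half-ester enolate generated with MgCl2 and Et3N forms the C7–C8 bond, acidification releases the β-keto acid 5, which loses CO2, and the acid chloride is far more electrophilic than the aryl acetate.

Step 4
Reactants: 6 ethyl 3-(4-acetoxy-3,5-dimethoxyphenyl)-3-oxopropanoate
Product: 7 ethyl 2-diazo-3-(4-acetoxy-3,5-dimethoxyphenyl)-3-oxopropanoate
Conditions: 4-acetamidobenzenesulfonyl azide, Et3N, MeCN, 0 °C to rt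
Reagents that add atoms: 4-acetamidobenzenesulfonyl azide, CC(=O)Nc1ccc(cc1)S(=O)(=O)N=[N+]=[N-]
Why: Regitz diazo transfer to the doubly activated methylene (C8) of a β-keto ester is reliable, and the mild amine base should leave the aryl acetate intact.

Step 5
Reactants: 7 ethyl 2-diazo-3-(4-acetoxy-3,5-dimethoxyphenyl)-3-oxopropanoate; 8 4-allyl-2,6-dimethoxyphenol
Product: 9 racemic ethyl 3-(4-acetoxy-3,5-dimethoxyphenyl)-2-(4-allyl-2,6-dimethoxyphenoxy)-3-oxopropanoate
Conditions: Rh2(OAc)4 (1 mol %), 8 (1.3 equiv), ClCH2CH2Cl, 75 °C, slow addition of 7
Reagents that add atoms: none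
Why: Carbene O–H insertion, in which loss of N2 from 7 at Rh2(OAc)4 gives an electrophilic acceptor/acceptor carbene that the phenolic oxygen captures under neutral conditions, is a known way to 2-aryloxy-3-oxo esters that avoids an SN2 reaction of a hindered phenoxide; excess phenol and slow addition should favour it over cyclopropanation of the allyl group and carbene dimerisation, and C8 is formed racemic.

Step 6
Reactants: 9 racemic ethyl 3-(4-acetoxy-3,5-dimethoxyphenyl)-2-(4-allyl-2,6-dimethoxyphenoxy)-3-oxopropanoate
Product: 10 ethyl (2R,3R)-3-(4-acetoxy-3,5-dimethoxyphenyl)-2-(4-allyl-2,6-dimethoxyphenoxy)-3-hydroxypropanoate (anti isomer)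
Conditions: ketoreductase (anti-(2R,3R)-selective hit from a panel), NADP+ (cat.), D-glucose, glucose dehydrogenase, KH2PO4/K2HPO4 buffer pH 7.0, DMSO (15% v/v), 30 °C
Reagents that add atoms: none
Why: Proposed new method: in the neutral phosphate buffer the C8 hydrogen of 9, flanked by the C7 ketone and the C9 ester and geminal to the ring B oxygen, should exchange through the enol faster than the ketone is reduced, while the enzyme binds only the (R)-configured keto ester productively and transfers the C4 hydride of NADPH (regenerated by glucose and glucose dehydrogenase) to one face of the C7 carbonyl; once C7 is a carbinol, C8 is no longer acidic and both centres are locked. The closest known reaction types are ketoreductase-catalysed dynamic reductive kinetic resolutions of 2-substituted 3-aryl-3-oxo esters and, in the oxidative direction, the stereospecific C7 dehydrogenation of arylglycerol β-aryl ethers by nicotinamide-dependent short-chain dehydrogenases of bacterial lignin catabolism, which shows that such active sites can hold this doubly arylated skeleton; what is new is the pairing of an aryl ketone on one side with a bulky aryloxy group on the other. No bond between heavy atoms forms and no ring is closed. C7 (R) is controlled by the active site, which fixes the face of hydride delivery, and C8 (R at the ester stage) by the enzyme's choice of one substrate enantiomer coupled to racemisation of the other. The step needs anti diastereoselectivity together with enantioselectivity, both of which must come from the enzyme selected in the panel screen, whereas the substrate secures the dynamic behaviour through its labile C8 hydrogen and keeps the ketone electrophilic through the ring A acetate, which prevents a deactivating para-phenoxide. Should the acetate be partly hydrolysed in the buffer, both products converge in step 7.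

Step 7
Reactants: 10 ethyl (2R,3R)-3-(4-acetoxy-3,5-dimethoxyphenyl)-2-(4-allyl-2,6-dimethoxyphenoxy)-3-hydroxypropanoate
Product: 11 (1R,2S)-2-(4-allyl-2,6-dimethoxyphenoxy)-1-(4-hydroxy-3,5-dimethoxyphenyl)propane-1,3-diol, the (7R,8S) erythro target CNP0419292.1
Conditions: LiAlH4 (3 equiv), THF, −20 to 0 °C; aq. potassium sodium tartrate, then NH4Cl to pH 6
Reagents that add atoms: none
Why: Hydride reduction of the ester to the C9 primary alcohol with simultaneous reductive cleavage of the aryl acetate should be fast because the C7 alkoxide formed first directs hydride to the neighbouring ester, no bond at C7 or C8 changes (the C8 descriptor becomes S only because C9 drops in priority), the isolated allyl alkene is inert to LiAlH4, and the weakly acidic work-up avoids benzylic ionisation.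

Compound list
1 | syringic acid (4-hydroxy-3,5-dimethoxybenzoic acid) | COc1cc(C(=O)O)cc(OC)c1O | starting material
2 | 4-acetoxy-3,5-dimethoxybenzoic acid | COc1cc(C(=O)O)cc(OC)c1OC(C)=O | intermediate
3 | 4-acetoxy-3,5-dimethoxybenzoyl chloride | COc1cc(C(=O)Cl)cc(OC)c1OC(C)=O | intermediate
4 | potassium ethyl malonate | CCOC(=O)CC(=O)[O-].[K+] | starting material
5 | 2-(4-acetoxy-3,5-dimethoxybenzoyl)malonic acid monoethyl ester (acylmalonic half ester, present as its magnesium salt until acidification) | CCOC(=O)C(C(=O)O)C(=O)c1cc(OC)c(OC(C)=O)c(OC)c1 | intermediate (not isolated)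
6 | ethyl 3-(4-acetoxy-3,5-dimethoxyphenyl)-3-oxopropanoate | CCOC(=O)CC(=O)c1cc(OC)c(OC(C)=O)c(OC)c1 | intermediate
7 | ethyl 2-diazo-3-(4-acetoxy-3,5-dimethoxyphenyl)-3-oxopropanoate | CCOC(=O)C(=[N+]=[N-])C(=O)c1cc(OC)c(OC(C)=O)c(OC)c1 | intermediate
8 | 4-allyl-2,6-dimethoxyphenol | C=CCc1cc(OC)c(O)c(OC)c1 | starting material
9 | racemic ethyl 3-(4-acetoxy-3,5-dimethoxyphenyl)-2-(4-allyl-2,6-dimethoxyphenoxy)-3-oxopropanoate | C=CCc1cc(OC)c(OC(C(=O)OCC)C(=O)c2cc(OC)c(OC(C)=O)c(OC)c2)c(OC)c1 | intermediate
10 | ethyl (2R,3R)-3-(4-acetoxy-3,5-dimethoxyphenyl)-2-(4-allyl-2,6-dimethoxyphenoxy)-3-hydroxypropanoate (anti) | C=CCc1cc(OC)c(O[C@@H](C(=O)OCC)[C@H](O)c2cc(OC)c(OC(C)=O)c(OC)c2)c(OC)c1 | intermediate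
11 | (1R,2S)-2-(4-allyl-2,6-dimethoxyphenoxy)-1-(4-hydroxy-3,5-dimethoxyphenyl)propane-1,3-diol, (7R,8S) erythro | C=CCc1cc(OC)c(O[C@@H](CO)[C@H](O)c2cc(OC)c(O)c(OC)c2)c(OC)c1 | target

Total step count: 7
Longest linear sequence: 7 steps (1 to 11); 4 and 8 enter as bought materials.

Steps most likely to fail

Step 6 (bears the label "Proposed new method:"). The risks are:
- no enzyme of the panel may bind the doubly arylated keto ester productively with anti diastereoselection, so reduction stalls or runs into the syn series;
- C8 exchange may be slower than expected, so conversion stops near half;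
- esterase impurities may hydrolyse the ethyl ester, after which decarboxylation would destroy C9.

The fallback uses known chemistry, sets out from 9 and comes back at 10. Compound 9 is reduced with NaBH4 in THF/EtOH at −30 °C, which is chemoselective for the ketone. Hydride reductions of aryl ketones bearing an α-(2,6-dimethoxyphenoxy) group are expected to give a useful share of the anti alcohol. The racemic anti hydroxy ester F1 is separated from its syn isomer on silica. The enantiomers of F1 are then resolved by preparative chromatography on a cellulose tris(3,5-dimethylphenylcarbamate) phase to give 10. Material of the wrong configuration can be returned to 9 by Dess–Martin oxidation, where C8 racemises again.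

Step 5. The carbene bound to Rh2(OAc)4 may be diverted to cyclopropanation of the allyl group, to attack on the electron-rich arene or to dimerisation, because the O–H of the doubly ortho-substituted phenol is hindered.

The fallback sets out from 8 and comes back at 9. Williamson etherification of 8 with ethyl bromoacetate (K2CO3, acetone, reflux) should give ethyl 2-(4-allyl-2,6-dimethoxyphenoxy)acetate F2. Its enolate is formed with LiN(SiMe3)2 in THF at −78 °C, with F2 and base both in twofold amount so that the second enolate equivalent deprotonates the product. The enolate is then C-acylated with acid chloride 3 in a crossed Claisen condensation and should give 9 after acidic quench.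

Step 7. Retro-aldol cleavage or C8 epimerisation of the β-alkoxide may compete under the basic LiAlH4 conditions before the ester is consumed. Benzylic ionisation of the freed p-hydroxybenzyl alcohol during work-up may also erode the anti configuration.

The fallback sets out from 10 and comes back at 11. The C7 hydroxyl is first silylated (TBSOTf, 2,6-lutidine, CH2Cl2, −78 to 0 °C) to the silyl ether F3, which cannot form a β-alkoxide. An excess of i-Bu2AlH (CH2Cl2, −78 to 0 °C) then reduces the ester and cleaves the acetate to give the 7-O-silyl diol F4. Bu4NF buffered with AcOH in THF at 0 °C removes the silyl group under nearly neutral conditions to give 11.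

Further compounds
F1 | step 6 | racemic ethyl (2R*,3R*)-3-(4-acetoxy-3,5-dimethoxyphenyl)-2-(4-allyl-2,6-dimethoxyphenoxy)-3-hydroxypropanoate (anti racemate, one enantiomer drawn) | C=CCc1cc(OC)c(O[C@@H](C(=O)OCC)[C@H](O)c2cc(OC)c(OC(C)=O)c(OC)c2)c(OC)c1
F2 | step 5 | ethyl 2-(4-allyl-2,6-dimethoxyphenoxy)acetate | C=CCc1cc(OC)c(OCC(=O)OCC)c(OC)c1
F3 | step 7 | ethyl (2R,3R)-3-(4-acetoxy-3,5-dimethoxyphenyl)-2-(4-allyl-2,6-dimethoxyphenoxy)-3-[(tert-butyldimethylsilyl)oxy]propanoate | C=CCc1cc(OC)c(O[C@@H](C(=O)OCC)[C@H](O[Si](C)(C)C(C)(C)C)c2cc(OC)c(OC(C)=O)c(OC)c2)c(OC)c1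
F4 | step 7 | 4-[(1R,2S)-2-(4-allyl-2,6-dimethoxyphenoxy)-1-[(tert-butyldimethylsilyl)oxy]-3-hydroxypropyl]-2,6-dimethoxyphenol | C=CCc1cc(OC)c(O[C@@H](CO)[C@H](O[Si](C)(C)C(C)(C)C)c2cc(OC)c(O)c(OC)c2)c(OC)c1
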